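**Strategy.** The plan cuts the cis-fused α-methyl-γ-butyrolactone off the cyclohexene ring (ring atoms C1, C9a, C9, C10, C11, C12; tuberostemonine numbering). An L-alanine-derived 6-hydroxyindoline that already carries the azepane and the side-chain lactone is dearomatised to a p-quinol. Its C10 carbonyl makes C11=C12 an enone, and α-iodination turns C12 into a Michael acceptor and C11 into an SN2 site. In the key step 5-methyl Meldrum's acid adds to C12 and its carboxylate displaces iodide at C11, so both lactone bonds and the C11, C12 and C13 stereocentres arise in one operation, anti to the C1 silyl ether. The remaining vinylogous amide is then converted into the C10-ethyl enamine.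

Key step: step 13

Remark: atoms are numbered N4; pyrrolidine C1, C2, C3, C9a; azepane C5–C9, C9a; cyclohexene C1, C9a, C9, C10, C11, C12; ring lactone O–C14(=O)–C13(CH3)–C12 with the ring oxygen on C11; side-chain lactone C18–C21 on C3; ethyl on C10. In these numbers the target is (1S,3S,10R,11R,12R,13S,18S,20S). Compounds 1, 4, 7, 14 and 21 are assumed to be commercial.

**Route**

Step 1
Reactants: 1 2-bromo-6-hydroxybenzaldehyde
Product: 2 2-(benzyloxy)-6-bromobenzaldehyde
Conditions: BnBr, K2CO3, DMF, rt
Reagents that add atoms: benzyl bromide, BrCc1ccccc1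
Why: Williamson etherification of the acidic phenol protects the oxygen that later becomes the C10 carbonyl; no stereocentre is formed.

Step 2
Reactants: 2 2-(benzyloxy)-6-bromobenzaldehyde
Product: 3 6-(benzyloxy)-2-bromo-3-iodobenzaldehyde
Conditions: NIS, TFA (0.3 equiv), MeCN, 60 °C
Reagents that add atoms: N-iodosuccinimide, O=C1CCC(=O)N1I
Why: Electrophilic aromatic iodination should go para to the benzyloxy group, a position that is also meta to the aldehyde and ortho to bromine, so all directors agree.

Step 3
Reactants: 3 6-(benzyloxy)-2-bromo-3-iodobenzaldehyde; 4 [2-(1,3-dioxolan-2-yl)ethyl]triphenylphosphonium bromide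
Product: 6 2-[(2Z)-3-[6-(benzyloxy)-2-bromo-3-iodophenyl]prop-2-en-1-yl]-1,3-dioxolane, via ylide 5 (not isolated)
Conditions: KHMDS, THF, −78 °C to rt
Reagents that add atoms: none
Why: Wittig olefination with a non-stabilised ylide under salt-free conditions should give the Z alkene (kinetic cis-oxaphosphetane, reinforced by the two ortho substituents), which installs C5–C8 in the geometry needed for the later seven-membered ring closure.

Step 4
Reactants: 6 the Z aryl iodide from step 3; 7 methyl (2R)-2-[(tert-butoxycarbonyl)amino]-3-iodopropanoate (Boc-3-iodo-L-alanine methyl ester)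
Product: 9 methyl (2S)-3-{4-(benzyloxy)-2-bromo-3-[(1Z)-3-(1,3-dioxolan-2-yl)prop-1-en-1-yl]phenyl}-2-[(tert-butoxycarbonyl)amino]propanoate, via alkylzinc iodide 8 (not isolated)
Conditions: 7, Zn dust, I2 (cat.), DMF, rt; then 6, Pd2(dba)3 (2.5 mol%), SPhos (5 mol%), 40 °C
Reagents that add atoms: none
Why: Zinc insertion into the C–I bond of 7 and Negishi cross-coupling should occur selectively at the aryl iodide (faster oxidative addition than at C–Br); the untouched L-amino acid centre becomes C3 (S).

Step 5
Reactants: 9 the aryl bromide amino ester from step 4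
Product: 10 1-tert-butyl 2-methyl (2S)-6-(benzyloxy)-7-[(1Z)-3-(1,3-dioxolan-2-yl)prop-1-en-1-yl]-2,3-dihydro-1H-indole-1,2-dicarboxylate
Conditions: Pd(OAc)2 (5 mol%), Xantphos (7.5 mol%), Cs2CO3, toluene, 100 °C
Reagents that add atoms: none
Why: Intramolecular Buchwald–Hartwig amidation of the carbamate N–H with the ortho C–Br bond closes the five-membered ring (N4–C9a bond), and the weak heterogeneous base should leave the α-centre intact.

Step 6
Reactants: 10 the N-Boc indoline from step 5
Product: 12 methyl (2S)-6-(benzyloxy)-1,7-(but-3-ene-1,4-diyl)indoline-2-carboxylate (alkene conjugated to the arene), via amino aldehyde 11 (not isolated)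
Conditions: TFA/H2O (9:1), CH2Cl2, 0 °C to rt; evaporate; NaBH(OAc)3, ClCH2CH2Cl, rt
Reagents that add atoms: none
Why: Acid removes the Boc group and the dioxolane, and the freed indoline N–H and aldehyde, held close by the Z alkene, undergo intramolecular reductive amination to the azepine ring (N4–C5 bond).

Step 7
Reactants: 12 the tricyclic amino ester from step 6
Product: 13 (2S)-6-(benzyloxy)-1,7-(but-3-ene-1,4-diyl)indoline-2-carbaldehyde
Conditions: DIBAL-H, CH2Cl2, −78 °C; Rochelle salt work-up
Reagents that add atoms: none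
Why: Partial reduction of the methyl ester stops at the aluminium hemiacetal at −78 °C and should give the α-amino aldehyde without epimerising C3; it is used at once.

Step 8
Reactants: 13 the aldehyde from step 7; 14 ethyl 2-[(trimethylsilyl)methyl]prop-2-enoate
Product: 16 (5S)-5-[(2S)-6-(benzyloxy)-1,7-(but-3-ene-1,4-diyl)indolin-2-yl]-3-methylideneoxolan-2-one, via hydroxy ester 15 (not isolated)
Conditions: SnCl4 (1.1 equiv), CH2Cl2, −78 °C, then 14; aqueous work-up; TsOH (cat.), CH2Cl2, rt
Reagents that add atoms: none
Why: Chelation-controlled Hosomi–Sakurai allylation: tin bridges the aldehyde oxygen and the α-nitrogen (Cram-chelate model), the allylsilane attacks from the side of the C3 hydrogen to give the syn amino alcohol (18S), and acid closes the α-methylene-γ-butyrolactone.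

Step 9
Reactants: 16 the α-methylene lactone from step 8
Product: 17 (3S,5S)-5-[(2S)-1,7-(butane-1,4-diyl)-6-hydroxyindolin-2-yl]-3-methyloxolan-2-one
Conditions: H2 (1 atm), 10% Pd/C, EtOAc/MeOH, rt
Reagents that add atoms: none
Why: Heterogeneous hydrogenation should add hydrogen to the exocyclic methylene from the face opposite to the C18 substituent (cis-lactone, 20S), saturate the styrenic C7=C8 bond and cleave the benzyl ether in one operation.

Step 10
Reactants: 17 the tricyclic aminophenol from step 9
Product: 18 p-quinol (1S,3S)-1-hydroxy-10-oxo-9(9a),11-diene carrying the (18S,20S)-lactone on C3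
Conditions: PhI(OAc)2, MeCN/H2O (4:1), 0 °C
Reagents that add atoms: water, O
Why: Hypervalent-iodine oxidative dearomatisation of the para-alkyl phenol: water should capture the phenoxenium ion at the para carbon C1 from the face opposite to the C3 substituent of the flat indoline (1S, OH trans to the side chain), and the product is stabilised as the vinylogous amide N4–C9a=C9–C10=O.

Step 11
Reactants: 18 the p-quinol from step 10
Product: 19 1-O-tert-butyldimethylsilyl ether of 18
Conditions: TBSOTf, 2,6-lutidine, CH2Cl2, 0 °C to rt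
Reagents that add atoms: tert-butyldimethylsilyl trifluoromethanesulfonate, CC(C)(C)[Si](C)(C)OS(=O)(=O)C(F)(F)F
Why: Silylation of the tertiary alcohol with the silyl triflate provides the bulky group that shields the C1–O face in step 13 and masks the hydroxyl in step 14.

Step 12
Reactants: 19 the silyl ether from step 11
Product: 20 11-iodo derivative of 19 (α-iodo enone)
Conditions: I2, pyridine, CH2Cl2, 0 °C to rt
Reagents that add atoms: iodine, II
Why: α-Iodination of the enone by a Baylis–Hillman-type sequence (pyridine adds to C12, the enolate is iodinated at C11, pyridine is lost) can occur only at C11, because C9 of the vinylogous amide is fully substituted.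

Step 13
Reactants: 20 the α-iodo enone from step 12; 21 2,2,5-trimethyl-1,3-dioxane-4,6-dione (5-methyl Meldrum's acid)
Product: 24 TBS-protected keto lactone (10-oxo; cis-fused C11–O/C12–C13 lactone on the face opposite to C1–O; C13 methyl cis to C1; 1S,3S,11S,12R,13S,18S,20S), via Michael adduct 22 (not isolated), via carboxy lactone 23 (not isolated)
Conditions: 21 (1.05 equiv), Et3N (1.1 equiv), MeCN, 0 °C to rt; then H2O, 90 °C
Reagents that add atoms: water, O
Why: Proposed new method: the ammonium salt of 21 adds as a soft carbon nucleophile to C12 of the α-iodo enone (Michael addition, C12–C13), the iodo enolate is protonated to the α-iodo ketone 22, hot water opens the Meldrum's ring with loss of acetone and one carboxylate displaces iodide at C11 (SN2, O–C11) to give 23, which decarboxylates to 24; the closest known reaction type is the Michael-initiated ring closure of α-halo enones with 1,3-dicarbonyl compounds to dihydrofurans, combined with the known Michael additions and hydrolysis–decarboxylation of Meldrum's acids. The lactone ring closes 5-exo-tet and can only be cis-fused, because the carboxylate sits on the C12–C13 bond and the epimerisable α-iodo ketone reacts through the epimer with iodine anti to it. C12 is controlled by the C1 silyl ether (attack anti to C1–O and syn to the C2 methylene), C11 by the cis ring fusion, and C13 by kinetic protonation of the lactone enol formed on decarboxylation from the convex face, which leaves the methyl group on the concave face next to C1. The step needs conjugate instead of carbonyl addition and reaction at C11=C12 instead of the N-conjugated C9=C9a bond, which the soft reversible donor and the fully substituted, deactivated vinylogous amide secure, and O- instead of C-alkylation at C11, which the quaternary C13 of the adduct secures since no cyclopropane can close.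

Step 14
Reactants: 24 the keto lactone from step 13
Product: 26 10-ethyl-9,10-didehydro iminium triflate (N4=C9a, C9=C10), via triflyloxy iminium triflate 25 (not isolated)
Conditions: Tf2O, CH2Cl2, −78 °C; then Et2CuLi, THF, −78 to −40 °C; non-aqueous work-up, used crude
Reagents that add atoms: trifluoromethanesulfonic anhydride, O=S(=O)(OS(=O)(=O)C(F)(F)F)C(F)(F)F; lithium diethylcuprate, [Li+].CC[Cu-]CC
Why: O-Triflation of the vinylogous amide gives a 3-triflyloxy-propeniminium salt in which C10 is an activated alkenyl triflate, and the cuprate should replace triflate by ethyl (alkenyl triflate–cuprate coupling) without touching the two lactones; no stereocentre is formed.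

Step 15
Reactants: 26 the unsaturated iminium triflate from step 14
Product: 27 1-O-tert-butyldimethylsilyl ether of the target
Conditions: Hantzsch ester (1.05 equiv), CH2Cl2, 0 °C to rt; aq. NaHCO3
Reagents that add atoms: none
Why: Conjugate hydride transfer from the dihydropyridine to the β-carbon C10 of the α,β-unsaturated iminium ion (iminium transfer hydrogenation) should occur from the face opposite to the cis-fused lactone, setting 10R (ethyl cis to O–C11) and leaving the C9=C9a enamine.

Step 16
Reactants: 27 the silyl-protected target from step 15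
Product: 28 target CNP0179500.1
Conditions: TBAF, AcOH (1:1), THF, 0 °C to rt
Reagents that add atoms: none
Why: Fluoride cleaves the tertiary silyl ether, and buffering with acetic acid should spare the base-sensitive C13 centre and the acid-sensitive α-hydroxy enamine.

**Compound list**

1 | 2-bromo-6-hydroxybenzaldehyde | O=Cc1c(O)cccc1Br | starting material
2 | 2-(benzyloxy)-6-bromobenzaldehyde | O=Cc1c(OCc2ccccc2)cccc1Br | intermediate
3 | 6-(benzyloxy)-2-bromo-3-iodobenzaldehyde | O=Cc1c(OCc2ccccc2)ccc(I)c1Br | intermediate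
4 | [2-(1,3-dioxolan-2-yl)ethyl]triphenylphosphonium bromide | [Br-].C1COC(CC[P+](c2ccccc2)(c2ccccc2)c2ccccc2)O1 | starting material
5 | [2-(1,3-dioxolan-2-yl)ethylidene]triphenylphosphorane (ylide) | C1COC(CC=P(c2ccccc2)(c2ccccc2)c2ccccc2)O1 | intermediate (not isolated)
6 | 2-[(2Z)-3-[6-(benzyloxy)-2-bromo-3-iodophenyl]prop-2-en-1-yl]-1,3-dioxolane | Brc1c(I)ccc(OCc2ccccc2)c1/C=C\CC1OCCO1 | intermediate
7 | methyl (2R)-2-[(tert-butoxycarbonyl)amino]-3-iodopropanoate (L-series) | CC(C)(C)OC(=O)N[C@@H](CI)C(=O)OC | starting material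
8 | alkylzinc iodide from 7 | CC(C)(C)OC(=O)N[C@@H](C[Zn]I)C(=O)OC | intermediate (not isolated)
9 | methyl (2S)-3-{4-(benzyloxy)-2-bromo-3-[(1Z)-3-(1,3-dioxolan-2-yl)prop-1-en-1-yl]phenyl}-2-[(tert-butoxycarbonyl)amino]propanoate | CC(C)(C)OC(=O)N[C@@H](Cc1ccc(OCc2ccccc2)c(/C=C\CC2OCCO2)c1Br)C(=O)OC | intermediate
10 | 1-tert-butyl 2-methyl (2S)-6-(benzyloxy)-7-[(1Z)-3-(1,3-dioxolan-2-yl)prop-1-en-1-yl]-2,3-dihydro-1H-indole-1,2-dicarboxylate | CC(C)(C)OC(=O)N1[C@H](C(=O)OC)Cc2ccc(OCc3ccccc3)c(/C=C\CC3OCCO3)c12 | intermediate
11 | methyl (2S)-6-(benzyloxy)-7-[(1Z)-4-oxobut-1-en-1-yl]indoline-2-carboxylate | O=CC/C=C\c1c(OCc2ccccc2)ccc2C[C@@H](C(=O)OC)Nc12 | intermediate (not isolated)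
12 | methyl (2S)-6-(benzyloxy)-1,7-(but-3-ene-1,4-diyl)indoline-2-carboxylate | O(Cc1ccccc1)c1ccc2c3c1C=CCCN3[C@H](C(=O)OC)C2 | intermediate
13 | (2S)-6-(benzyloxy)-1,7-(but-3-ene-1,4-diyl)indoline-2-carbaldehyde | O(Cc1ccccc1)c1ccc2c3c1C=CCCN3[C@H](C=O)C2 | intermediate
14 | ethyl 2-[(trimethylsilyl)methyl]prop-2-enoate | CCOC(=O)C(=C)C[Si](C)(C)C | starting material
15 | ethyl (4S)-4-[(2S)-6-(benzyloxy)-1,7-(but-3-ene-1,4-diyl)indolin-2-yl]-4-hydroxy-2-methylidenebutanoate | O(Cc1ccccc1)c1ccc2c3c1C=CCCN3[C@H]([C@@H](O)CC(=C)C(=O)OCC)C2 | intermediate (not isolated)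
16 | (5S)-5-[(2S)-6-(benzyloxy)-1,7-(but-3-ene-1,4-diyl)indolin-2-yl]-3-methylideneoxolan-2-one | O(Cc1ccccc1)c1ccc2c3c1C=CCCN3[C@H]([C@@H]4CC(=C)C(=O)O4)C2 | intermediate
17 | (3S,5S)-5-[(2S)-1,7-(butane-1,4-diyl)-6-hydroxyindolin-2-yl]-3-methyloxolan-2-one | Oc1ccc2c3c1CCCCN3[C@H]([C@@H]4C[C@H](C)C(=O)O4)C2 | intermediate
18 | p-quinol: (1S,3S)-1-hydroxy-10-oxo tricycle with C9=C9a and C11=C12, (18S,20S)-lactone on C3 | O=C1C2=C3N(CCCC2)[C@H]([C@@H]4C[C@H](C)C(=O)O4)C[C@]3(O)C=C1 | intermediate
19 | 1-O-TBS ether of 18 | O=C1C2=C3N(CCCC2)[C@H]([C@@H]4C[C@H](C)C(=O)O4)C[C@]3(O[Si](C)(C)C(C)(C)C)C=C1 | intermediate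
20 | 11-iodo derivative of 19 | O=C1C2=C3N(CCCC2)[C@H]([C@@H]4C[C@H](C)C(=O)O4)C[C@]3(O[Si](C)(C)C(C)(C)C)C=C1I | intermediate
21 | 2,2,5-trimethyl-1,3-dioxane-4,6-dione | CC1C(=O)OC(C)(C)OC1=O | starting material
22 | Michael adduct: 11-iodo-10-oxo compound with the 5-methyl Meldrum's unit on C12 (12S; C11 epimers) | O=C1C2=C3N(CCCC2)[C@H]([C@@H]4C[C@H](C)C(=O)O4)C[C@]3(O[Si](C)(C)C(C)(C)C)[C@H](C5(C)C(=O)OC(C)(C)OC5=O)C1I | intermediate (not isolated)
23 | 13-carboxy lactone (cis-fused at C11/C12; C13 epimers) | O=C1C2=C3N(CCCC2)[C@H]([C@@H]4C[C@H](C)C(=O)O4)C[C@]3(O[Si](C)(C)C(C)(C)C)[C@H]5[C@@H]1OC(=O)C5(C)C(=O)O | intermediate (not isolated)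
24 | TBS-protected keto lactone (1S,3S,11S,12R,13S,18S,20S) | O=C1C2=C3N(CCCC2)[C@H]([C@@H]4C[C@H](C)C(=O)O4)C[C@]3(O[Si](C)(C)C(C)(C)C)[C@H]5[C@@H]1OC(=O)[C@H]5C | intermediate
25 | 10-triflyloxy-9,10-didehydro iminium triflate (N4=C9a) | FC(F)(F)S(=O)(=O)OC1=C2C3=[N+](CCCC2)[C@H]([C@@H]4C[C@H](C)C(=O)O4)C[C@]3(O[Si](C)(C)C(C)(C)C)[C@H]5[C@@H]1OC(=O)[C@H]5C.[O-]S(=O)(=O)C(F)(F)F | intermediate (not isolated)
26 | 10-ethyl-9,10-didehydro iminium triflate (N4=C9a, C9=C10) | CCC1=C2C3=[N+](CCCC2)[C@H]([C@@H]4C[C@H](C)C(=O)O4)C[C@]3(O[Si](C)(C)C(C)(C)C)[C@H]5[C@@H]1OC(=O)[C@H]5C.[O-]S(=O)(=O)C(F)(F)F | intermediate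
27 | 1-O-TBS ether of the target | CC[C@@H]1C2=C3N(CCCC2)[C@H]([C@@H]4C[C@H](C)C(=O)O4)C[C@]3(O[Si](C)(C)C(C)(C)C)[C@H]5[C@@H]1OC(=O)[C@H]5C | intermediate
28 | CNP0179500.1 (1S,3S,10R,11R,12R,13S,18S,20S) | CC[C@@H]1C2=C3N(CCCC2)[C@H]([C@@H]2C[C@H](C)C(=O)O2)C[C@]3(O)[C@H]2[C@@H]1OC(=O)[C@H]2C | target

**Totals and risks**

Total steps: 16. Longest linear sequence: 16 steps (1 to 28); 4, 7, 14 and 21 enter as purchased building blocks.

Steps most likely to fail:

1. Step 13 (Proposed new method). The quaternary donor may add too slowly to the congested C12. The iodide may be lost by halophilic attack or by dehydroiodination of 22 before the carboxylate is unmasked. Protonation at C13 may be poorly face-selective. The fallback uses known chemistry, sets out from 19 and forms the C–O bond oxidatively instead of by displacement. Amine-catalysed Michael addition of 21 to the plain enone 19 gives the Meldrum's adduct F1. Aqueous hydrolysis with loss of acetone gives the methylmalonic acid F2. Hypervalent-iodine α-lactonisation of this 5-oxo acid with PhI(OH)OTs closes O–C11 and gives 23, whose thermal decarboxylation returns to the route at 24.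

2. Step 10. The iodane may oxidise the aniline nitrogen (dehydrogenation towards the indole), attack may occur ortho instead of para, or water may add with poor facial selectivity. The fallback sets out from 17 and replaces the two-electron iodane oxidation by photo-oxygenation of the phenolate (O2, rose bengal, visible light, Cs2CO3, MeOH, −20 °C). Capture of singlet oxygen at the para carbon gives the hydroperoxide F3, which Me2S reduces to 18, where the route is rejoined.

3. Step 15. Hydride may be delivered to the iminium carbon C9a instead of C10, or the enamine may be over-reduced through its iminium tautomer. The fallback sets out from 26 and reduces the C=C bond instead of using a hydride donor. Hydrogenation of C9=C10 over Pd/C (H2, EtOAc), from the face opposite to the lactone, gives the saturated iminium triflate F4, and aqueous NaHCO3 removes the C9 proton to give the enamine 27, where the route is rejoined.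

**Further compounds**

F1 | step 13 | Michael adduct of 21 with 19 (10-oxo, C11 methylene, Meldrum's unit on C12) | O=C1C2=C3N(CCCC2)[C@H]([C@@H]4C[C@H](C)C(=O)O4)C[C@]3(O[Si](C)(C)C(C)(C)C)[C@H](C5(C)C(=O)OC(C)(C)OC5=O)C1
F2 | step 13 | methylmalonic acid from hydrolysis of F1 | O=C1C2=C3N(CCCC2)[C@H]([C@@H]4C[C@H](C)C(=O)O4)C[C@]3(O[Si](C)(C)C(C)(C)C)[C@H](C(C)(C(=O)O)C(=O)O)C1
F3 | step 10 | 1-hydroperoxy analogue of 18 | O=C1C2=C3N(CCCC2)[C@H]([C@@H]4C[C@H](C)C(=O)O4)C[C@]3(OO)C=C1
F4 | step 15 | 9,10-dihydro iminium triflate (N4=C9a; C9 configuration lost in the next operation) | CC[C@@H]1C2C3=[N+](CCCC2)[C@H]([C@@H]4C[C@H](C)C(=O)O4)C[C@]3(O[Si](C)(C)C(C)(C)C)[C@H]5[C@@H]1OC(=O)[C@H]5C.[O-]S(=O)(=O)C(F)(F)F
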